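**Retrosynthetic overview**
- Last operation: chelation-controlled cleavage of the C8 methyl ether of the 6,8-dimethoxy keto-lactone.
- Key C–C bond C5'–C6' (side chain numbered outward from C3): a pent-4-enyl side chain is hydroborated and the primary alkylborane is joined to the α-carbon of 1-bromohexan-2-one, which serves as an enolonium (a2) equivalent. This is done late, on the unprotected lactone.
- Lactone ring (the only ring made; the benzene ring is bought): aryl–C4 bond from ortho-lithiated N,N-diethyl-2,4-dimethoxybenzamide and a terminal epoxide, then acid lactonisation (C1–O2 bond).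
- C3 stereocentre: chiral pool, (R)-epichlorohydrin used as a three-carbon linchpin (butenyl Grignard on one side, aryl on the other); it is never a reacting centre afterwards.
- Ring order: benzene ring purchased, lactone ring closed in step 3, no further rings.

Assumption: the SMILES encodes the (R) configuration at C3 (priorities O > C4 > C1' > H), and catalog reagents such as but-3-en-1-ylmagnesium bromide and 1-bromohexan-2-one count as commercial.

**Route**

Step 1
Reactants: 1 2,4-dimethoxybenzoyl chloride
Product: 2 N,N-diethyl-2,4-dimethoxybenzamide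
Conditions: Et2NH (1.2 equiv), 2 M aq. NaOH, CH2Cl2, 0 °C → rt
Reagents that add atoms: diethylamine, CCNCC
Why: Schotten–Baumann N-acylation of a secondary amine by an aroyl chloride is fast and clean and installs the tertiary amide that will direct the ortho-lithiation, with no stereocentre involved.

Step 2
Reactants: 3 (R)-epichlorohydrin; 4 but-3-en-1-ylmagnesium bromide
Product: 6 (R)-2-(pent-4-en-1-yl)oxirane, via chlorohydrin 5 (not isolated)
Conditions: 4 (1.15 equiv), CuI (5 mol %), THF, −40 → −20 °C; H2O quench; crude 5, powdered NaOH, Et2O, rt; distil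
Reagents that add atoms: none
Why: Copper-catalysed Grignard opening of the epoxide at its unsubstituted carbon (much faster than displacement of the primary chloride) followed by Williamson-type closure of the chlorohydrin onto the CH2Cl carbon builds the new epoxide without breaking any bond at the carbinol carbon, so the (R) centre of 3 is carried over unchanged as the (R) centre of 6.

Step 3
Reactants: 2 N,N-diethyl-2,4-dimethoxybenzamide; 6 (R)-2-(pent-4-en-1-yl)oxirane
Product: 9 (R)-6,8-dimethoxy-3-(pent-4-en-1-yl)isochroman-1-one, via aryllithium 7 (not isolated), via hydroxy amide 8 (not isolated)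
Conditions: 2 (1.3 equiv), s-BuLi (1.3 equiv), TMEDA (1.3 equiv), THF, −78 °C, 1 h; 6 (1.0 equiv), BF3·OEt2 (3 equiv), −78 °C; H2O; crude 8, TsOH·H2O (20 mol %), PhMe, reflux
Reagents that add atoms: none
Why: Directed ortho-metalation (the tertiary amide outranks the methoxy groups, so lithium goes to C6), BF3-assisted SN2 opening of 6 at its terminal carbon and acid-catalysed lactonisation of the hydroxy amide with loss of diethylamine close the lactone ring, and because only the CH2 carbon of the epoxide is attacked and the lactonisation acylates oxygen, C3 keeps the (R) configuration delivered by 6.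

Step 4
Reactants: 9 (R)-6,8-dimethoxy-3-(pent-4-en-1-yl)isochroman-1-one; 10 1-bromohexan-2-one
Product: 12 (R)-6,8-dimethoxy-3-(7-oxoundecyl)isochroman-1-one, via B-alkyl-9-BBN 11 (not isolated)
Conditions: 9-BBN (1.2 equiv), THF, 0 °C → rt, 3 h; then 10 (1.3 equiv), potassium 2,6-di-tert-butylphenoxide (1.3 equiv, preformed THF solution, slow addition), 0 °C, 1 h; aq. NH4Cl
Reagents that add atoms: none
Why: Brown α-alkylation of an α-bromoketone by a B-alkyl-9-BBN, in which anti-Markovnikov hydroboration places boron on C5', the bromo-enolate of 10 adds to boron and the primary alkyl group then shifts from boron to the α-carbon with loss of bromide (1,2-metalate rearrangement), so that 10 acts as an enolonium (a2) equivalent and the new C5'–C6' bond joins a ketone α-carbon to an alkyl-metal carbon, two centres that are both normally nucleophilic, while the remote C3 stereocentre is not involved.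

Step 5
Reactants: 12 (R)-6,8-dimethoxy-3-(7-oxoundecyl)isochroman-1-one
Product: 13 (R)-8-hydroxy-6-methoxy-3-(7-oxoundecyl)isochroman-1-one
Conditions: BCl3 (2.5 equiv, 1 M in CH2Cl2), CH2Cl2, −78 → 0 °C; aq. NaHCO3
Reagents that add atoms: none
Why: Chelation-controlled Lewis-acid ether cleavage, in which BCl3 bridges the lactone carbonyl and the peri C8 methoxy oxygen in a six-membered chelate so that chloride removes only that methyl group, leaving the C6 methyl ether, the ketone and the C3 stereocentre untouched.

**Compound list**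

1 | 2,4-dimethoxybenzoyl chloride | COc1ccc(C(=O)Cl)c(OC)c1 | starting material
2 | N,N-diethyl-2,4-dimethoxybenzamide | CCN(CC)C(=O)c1ccc(OC)cc1OC | intermediate
3 | (R)-epichlorohydrin, (R)-2-(chloromethyl)oxirane | ClC[C@H]1CO1 | starting material
4 | but-3-en-1-ylmagnesium bromide | C=CCC[Mg]Br | starting material
5 | (R)-1-chlorohept-6-en-2-ol | ClC[C@H](O)CCCC=C | intermediate
6 | (R)-2-(pent-4-en-1-yl)oxirane | C=CCCC[C@@H]1CO1 | intermediate
7 | [2-(diethylcarbamoyl)-3,5-dimethoxyphenyl]lithium | [Li]c1cc(OC)cc(OC)c1C(=O)N(CC)CC | intermediate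
8 | (R)-N,N-diethyl-2-(2-hydroxyhept-6-en-1-yl)-4,6-dimethoxybenzamide | C=CCCC[C@@H](O)Cc1cc(OC)cc(OC)c1C(=O)N(CC)CC | intermediate
9 | (R)-6,8-dimethoxy-3-(pent-4-en-1-yl)isochroman-1-one | C=CCCC[C@@H]1Cc2cc(OC)cc(OC)c2C(=O)O1 | intermediate
10 | 1-bromohexan-2-one | CCCCC(=O)CBr | starting material
11 | (R)-3-[5-(9-borabicyclo[3.3.1]nonan-9-yl)pentyl]-6,8-dimethoxyisochroman-1-one | B1(C2CCCC1CCC2)CCCCC[C@@H]1Cc2cc(OC)cc(OC)c2C(=O)O1 | intermediate
12 | (R)-6,8-dimethoxy-3-(7-oxoundecyl)isochroman-1-one | CCCCC(=O)CCCCCC[C@@H]1Cc2cc(OC)cc(OC)c2C(=O)O1 | intermediate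
13 | (R)-8-hydroxy-6-methoxy-3-(7-oxoundecyl)isochroman-1-one | CCCCC(=O)CCCCCC[C@@H]1Cc2cc(OC)cc(O)c2C(=O)O1 | target

**Step count**

Total step count: 5. Longest linear sequence: 4 steps (3 → 6 → 9 → 12 → 13; the branch 1 → 2 joins at step 3 and is equally long).

**Steps most likely to fail, with fallbacks**

Step 4 is the riskiest. 9-BBN may slowly reduce the lactone, the bromoketone may self-condense under base, and transfer of the alkyl group from boron may be incomplete. The fallback sets out from 9 and 10 and returns at 12, and replaces the boron ate chemistry by a radical atom-transfer addition. Irradiate 9 with 10 (2 equiv) and fac-Ir(ppy)3 (1 mol %) in MeCN under blue LEDs. The electrophilic α-keto radical from 10 adds to the terminal alkene carbon and bromine is transferred to C4', giving (3R)-3-(4-bromo-7-oxoundecyl)-6,8-dimethoxyisochroman-1-one F1 as a mixture of C4' epimers. Reduction of the secondary bromide with Bu3SnH and AIBN in toluene at 80 °C then gives 12.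

Step 3 is the second risk. The chelated aryllithium may open the epoxide sluggishly, BF3 is partly tied up by TMEDA, and the lithiated amide can self-condense if it warms. The fallback sets out from 6 and returns at 9, and builds the lactone carbonyl last. Prepare (3,5-dimethoxyphenyl)magnesium bromide F2 from 1-bromo-3,5-dimethoxybenzene and Mg in THF, and open 6 with it under CuI catalysis (10 mol %, −30 → 0 °C) to give (R)-1-(3,5-dimethoxyphenyl)hept-6-en-2-ol F3. Brominate the ring position next to the side chain with NBS in MeCN at 0 °C to give (R)-1-(2-bromo-3,5-dimethoxyphenyl)hept-6-en-2-ol F4. Close the ring by carbonylative lactonisation (Pd(OAc)2, Xantphos, CO 1 atm, K2CO3, toluene, 90 °C) to arrive at 9.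

Step 5 is the third risk. The enolisable ketone may suffer aldol chemistry under BCl3, and the C6 ether may be lost if the reaction is over-run. The fallback sets out from 9 and returns at 13, and demethylates before the ketone exists. BCl3 in CH2Cl2 (−78 → 0 °C) converts 9 into (R)-8-hydroxy-6-methoxy-3-(pent-4-en-1-yl)isochroman-1-one F5. Hydroboration with 2.2 equiv of 9-BBN then gives (R)-3-[5-(9-borabicyclo[3.3.1]nonan-9-yl)pentyl]-8-[(9-borabicyclo[3.3.1]nonan-9-yl)oxy]-6-methoxyisochroman-1-one F6, in which the phenol is masked as its borinate. F6 is alkylated with 10 and potassium 2,6-di-tert-butylphenoxide as in step 4, and aqueous work-up hydrolyses the aryl borinate and delivers 13 directly.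

**Further compounds**

F1 | step 4 | (3R)-3-(4-bromo-7-oxoundecyl)-6,8-dimethoxyisochroman-1-one (both C4' epimers) | CCCCC(=O)CCC(Br)CCC[C@@H]1Cc2cc(OC)cc(OC)c2C(=O)O1
F2 | step 3 | (3,5-dimethoxyphenyl)magnesium bromide | COc1cc(OC)cc([Mg]Br)c1
F3 | step 3 | (R)-1-(3,5-dimethoxyphenyl)hept-6-en-2-ol | C=CCCC[C@@H](O)Cc1cc(OC)cc(OC)c1
F4 | step 3 | (R)-1-(2-bromo-3,5-dimethoxyphenyl)hept-6-en-2-ol | C=CCCC[C@@H](O)Cc1cc(OC)cc(OC)c1Br
F5 | step 5 | (R)-8-hydroxy-6-methoxy-3-(pent-4-en-1-yl)isochroman-1-one | C=CCCC[C@@H]1Cc2cc(OC)cc(O)c2C(=O)O1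
F6 | step 5 | (R)-3-[5-(9-borabicyclo[3.3.1]nonan-9-yl)pentyl]-8-[(9-borabicyclo[3.3.1]nonan-9-yl)oxy]-6-methoxyisochroman-1-one | B1(C2CCCC1CCC2)CCCCC[C@@H]1Cc2cc(OC)cc(OB3C4CCCC3CCC4)c2C(=O)O1
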